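(The constants used here belong to no real substance; the flask was simulated.)

Two questions are put to this flask, and one rule for the dissolved coupling partner serves both.

- amount of bis adduct at 3.0 d, in percent of the substrate charged
- concentration of coupling partner in solution at 3.0 d, in percent of saturation

    gas ⇌ coupling partner, rate k1*(csat - [coupling partner]) (k1 = 0.0039 min⁻¹, csat = 44 mM)
    coupling partner + single product → bis adduct (k2 = 0.024 M⁻¹ min⁻¹)
    coupling partner + tris adduct → tetra adduct (k3 = 0.12 M⁻¹ min⁻¹)
    coupling partner + bis adduct → tris adduct (k4 = 0.0030 M⁻¹ min⁻¹)
    substrate + coupling partner → single product (k5 = 0.042 M⁻¹ min⁻¹)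

substrate 0.30 M; gas 44 mM (held); time 3.0 d

Write a, m, d, t for the fractions of the charge standing as substrate, single product, bis adduct and tris adduct, and s for the coupling partner as a fraction of saturation. The partner's opening half-life against substrate, 0.92 h, is short beside 3.0 d, so you may let transfer balance consumption at each moment:

s/(1 − s) = T/g, with g = a + 0.571 m + 0.0714 d + 2.86 t

Here g is the consumption relative to its opening value, and T, the transfer number, is the transfer coefficient over the opening pseudo-first-order consumption constant: 0.310.

Solve the two ends. At the opening g is 1, so s is 23.6%. For pure single product g is 0.571, so s is 35.1%. Their mean, times saturation, time and the substrate constant, gives the exposure x = 2.35: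

a = 9.58%, m = 38.7%, d = 51.7%

But bis adduct passes on. Counting it at d/2 on average costs 4.33%, leaving 47.4%.

A worse objection: these fractions put s at 46.9%, higher than my end value, so the exposure was too small. Joining 23.6% to 46.9% instead gives x = 2.81, then:

a = 5.99%, m = 32.7%, d = 55.1%, s = 51.9%

I suspect a straight mean overstates a rising s, so I commit between the passes: 51.2% of bis adduct and s near 49.4%.

The forecast says 53% and 46.5%, higher in bis adduct and lower in s, and it too treats the dissolved partner as steady, on the ground that “its consumption and transfer are both fast compared with 3 d”.

The flask holds 53.1% as bis adduct and stands at 46.5% of saturation, as the forecast said, with the partner made 1.04 times as fast as it is used, each step taken net. Its fractions at 3.00 d give g = 0.343, so the rule yields 47.5%. In the neighbour flask charged with 0.075 M, T becomes 1.24 and its fractions give g = 0.153, so the rule yields 89.0%, and that flask reads 88.3%.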